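**Plan**

- Ring numbering: ring A is C1 (OH), C2, C3, C4 (Br), C5, C6 (O-aryl); ring B is C1' (ether O), C2' (OH), C5' and C6' (Br).
- Retrosynthesis: the target is cut first at the O–CH3 bond of a ring B methyl ether and at a temporary C2–CO2H bond, then at C2–C3 and C5–C6 of ring A, then at the ether bond O–C6, and last at C1'–O of ring B.
- Feature used: ring A is a C6–C1–C2 ketone unit plus a symmetric C3–C4(Br)–C5 dialdehyde unit. The ether oxygen on C1', flanked by C2'–O and C6'–Br, can therefore be bonded to C6 while C6 is still an sp3 CH2.
- Forward: ring B is bought as 3,4-dibromoanisole and oxygenated at C1'. A Williamson alkylation gives the 4-aryloxyacetoacetate. Its bis-silyl dienol ether and O-silylated 2-bromomalonaldehyde then close ring A, the only ring formed, as a salicylate.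
- End game: saponification, protodecarboxylation at C2 and O-demethylation.
- Stereochemistry: none arises; the target has no stereocentre and no stereogenic double bond.

Key step: step 6

Remark: 8 is drawn as the dialdehyde although it is mainly enolised. The C=C geometries of 6, 7 and 9 are left undefined, because all of these carbons end up in aromatic ring A.

**Step 1**
Reactants: 1 3,4-dibromoanisole
Product: 3 2,3-dibromo-6-methoxyphenol, via lithium aryltriisopropoxyborate 2 (not isolated)
Conditions: lithium 2,2,6,6-tetramethylpiperidide (from 2,2,6,6-tetramethylpiperidine, n-BuLi) added to 1 and B(OiPr)3, THF, −78 °C; then AcOH, 30% aq. H2O2, 0 → 20 °C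
Reagents that add atoms: triisopropyl borate, CC(C)OB(OC(C)C)OC(C)C (boron and isopropoxy groups of 2); lithium 2,2,6,6-tetramethylpiperidide, [Li]N1C(C)(C)CCCC1(C)C (lithium of 2); hydrogen peroxide, OO (phenol oxygen of 3)
Why: Directed ortho-metalation with in situ borate trapping should remove the most acidic hydrogen, the one between OMe and Br, and capture the aryllithium before it can lose LiBr; boronate oxidation (1,2-aryl shift from boron to oxygen) then places the hydroxyl at that carbon.

**Step 2**
Reactants: 3 2,3-dibromo-6-methoxyphenol; 4 methyl 4-chloro-3-oxobutanoate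
Product: 5 methyl 4-(2,3-dibromo-6-methoxyphenoxy)-3-oxobutanoate
Conditions: NaH (2.2 equiv), THF/DMF, 0 °C; then 4, 0 → 50 °C; aq. HCl work-up
Reagents that add atoms: none
Why: Williamson O-alkylation, a known route to 4-aryloxyacetoacetates; the second equivalent of NaH holds the chloroketoester as its enolate, so the phenoxide should displace the primary chloride.

**Step 3**
Reactants: 5 methyl 4-(2,3-dibromo-6-methoxyphenoxy)-3-oxobutanoate
Product: 6 methyl 4-(2,3-dibromo-6-methoxyphenoxy)-3-(trimethylsilyloxy)but-2-enoate
Conditions: Me3SiCl, Et3N, toluene, 20 °C; filtration under argon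
Reagents that add atoms: chlorotrimethylsilane, C[Si](C)(C)Cl
Why: O-silylation of the enolised β-ketoester is the standard first stage in making 1,3-bis(silyloxy)-1,3-dienes and should give the 3-silyloxy-2-enoate.

**Step 4**
Reactants: 6 methyl 4-(2,3-dibromo-6-methoxyphenoxy)-3-(trimethylsilyloxy)but-2-enoate
Product: 7 1-methoxy-4-(2,3-dibromo-6-methoxyphenoxy)-1,3-bis(trimethylsilyloxy)buta-1,3-diene
Conditions: lithium diisopropylamide (1.05 equiv), THF, −78 °C; then Me3SiCl, −78 → 20 °C
Reagents that add atoms: chlorotrimethylsilane, C[Si](C)(C)Cl
Why: γ-Deprotonation of the silyloxy enoate and O-silylation of the dienolate (silyl dienol ether formation) should give the diene; the CH2 activated by the vinylogous ester and the aryloxy group is far more acidic than any aryl C–H, and the base is kept near one equivalent.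

**Step 5**
Reactants: 8 2-bromomalonaldehyde
Product: 9 2-bromo-3-(trimethylsilyloxy)prop-2-enal
Conditions: Me3SiCl, Et3N, CH2Cl2, 0 → 20 °C; filtration under argon, used crude
Reagents that add atoms: chlorotrimethylsilane, C[Si](C)(C)Cl
Why: O-silylation of the acidic enol gives the 3-silyloxy-2-enal type of masked dielectrophile used in formal (3+3) cyclisations and removes the acidic OH that would protodesilylate 7.

**Step 6**
Reactants: 7 1-methoxy-4-(2,3-dibromo-6-methoxyphenoxy)-1,3-bis(trimethylsilyloxy)buta-1,3-diene; 9 2-bromo-3-(trimethylsilyloxy)prop-2-enal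
Product: 10 methyl 5-bromo-3-(2,3-dibromo-6-methoxyphenoxy)-2-hydroxybenzoate
Conditions: TiCl4 (1.1 equiv), 4 Å molecular sieves, CH2Cl2, −78 → 20 °C; then 10% aq. HCl
Reagents that add atoms: none
Why: TiCl4 activates 9, and the terminal, aryloxy-bearing carbon of diene 7 (C6 of ring A) adds to one masked formyl carbon in a vinylogous Mukaiyama aldol step (C5–C6), after which loss of silanolate leaves a bromo-enal tethered to a titanium-chelated β-ketoester. The ester-bearing carbon C2 then adds to the second formyl carbon (C2–C3) in a 6-(enolendo)-exo-trig aldol closure of ring A, the enol bond C1=C2 lying inside the new ring, and loss of water with tautomerisation gives the salicylate. The closest known reaction is the TiCl4-mediated formal (3+3) cyclisation of 1,3-bis(silyloxy)-1,3-butadienes, 4-aryloxy dienes included, with 3-silyloxy-2-en-1-ones and their 2-halo analogues to salicylates. No stereocentre is formed. The step needs closure through carbon and survival of the C4–Br bond; neutral silyl enol ethers under a Lewis acid offer no free enolate oxygen and no base for furan formation or bromide displacement, and aromatisation makes the closure irreversible. The dielectrophile is symmetric, so either order of bond formation leads to the same product, and both ortho positions of ring B are substituted, so no Friedel–Crafts closure onto ring B can compete.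

**Step 7**
Reactants: 10 methyl 5-bromo-3-(2,3-dibromo-6-methoxyphenoxy)-2-hydroxybenzoate
Product: 11 5-bromo-3-(2,3-dibromo-6-methoxyphenoxy)-2-hydroxybenzoic acid
Conditions: NaOH (5 equiv), MeOH/H2O, 65 °C; then aq. HCl
Reagents that add atoms: sodium hydroxide, [Na+].[OH-] (one carboxyl oxygen)
Why: Saponification (acyl–oxygen ester hydrolysis) of the hydrogen-bonded methyl salicylate needs excess hydroxide and heat, conditions to which the aryl bromides and the diaryl ether are inert.

**Step 8**
Reactants: 11 5-bromo-3-(2,3-dibromo-6-methoxyphenoxy)-2-hydroxybenzoic acid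
Product: 12 4-bromo-2-(2,3-dibromo-6-methoxyphenoxy)phenol
Conditions: quinoline, 200 °C, N2
Reagents that add atoms: none
Why: Thermal protodecarboxylation of a salicylic acid proceeds by ipso-protonation at C2 through the keto tautomer, assisted by the ortho hydroxyl; no copper is present, so the three C–Br bonds should stay untouched.

**Step 9**
Reactants: 12 4-bromo-2-(2,3-dibromo-6-methoxyphenoxy)phenol
Product: 13 3,4-dibromo-2-(5-bromo-2-hydroxyphenoxy)phenol
Conditions: BBr3 (3 equiv), CH2Cl2, −78 → 0 °C; then H2O
Reagents that add atoms: none
Why: BBr3 cleavage of the aryl methyl ether goes by bromide attack on the methyl group of the boron-complexed ether; the diaryl ether offers no sp3 carbon for this attack and should remain intact.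

**Compound list**

1 | 3,4-dibromoanisole (1,2-dibromo-4-methoxybenzene) | COc1ccc(Br)c(Br)c1 | starting material
2 | lithium (2,3-dibromo-6-methoxyphenyl)triisopropoxyborate (not isolated) | [Li+].COc1ccc(Br)c(Br)c1[B-](OC(C)C)(OC(C)C)OC(C)C | intermediate
3 | 2,3-dibromo-6-methoxyphenol | COc1ccc(Br)c(Br)c1O | intermediate
4 | methyl 4-chloro-3-oxobutanoate (methyl 4-chloroacetoacetate) | COC(=O)CC(=O)CCl | starting material
5 | methyl 4-(2,3-dibromo-6-methoxyphenoxy)-3-oxobutanoate | COC(=O)CC(=O)COc1c(OC)ccc(Br)c1Br | intermediate
6 | methyl 4-(2,3-dibromo-6-methoxyphenoxy)-3-(trimethylsilyloxy)but-2-enoate | COC(=O)C=C(COc1c(OC)ccc(Br)c1Br)O[Si](C)(C)C | intermediate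
7 | 1-methoxy-4-(2,3-dibromo-6-methoxyphenoxy)-1,3-bis(trimethylsilyloxy)buta-1,3-diene | COC(O[Si](C)(C)C)=CC(O[Si](C)(C)C)=COc1c(OC)ccc(Br)c1Br | intermediate
8 | 2-bromomalonaldehyde | O=CC(Br)C=O | starting material
9 | 2-bromo-3-(trimethylsilyloxy)prop-2-enal | C[Si](C)(C)OC=C(Br)C=O | intermediate
10 | methyl 5-bromo-3-(2,3-dibromo-6-methoxyphenoxy)-2-hydroxybenzoate | COC(=O)c1cc(Br)cc(Oc2c(OC)ccc(Br)c2Br)c1O | intermediate
11 | 5-bromo-3-(2,3-dibromo-6-methoxyphenoxy)-2-hydroxybenzoic acid | OC(=O)c1cc(Br)cc(Oc2c(OC)ccc(Br)c2Br)c1O | intermediate
12 | 4-bromo-2-(2,3-dibromo-6-methoxyphenoxy)phenol | COc1ccc(Br)c(Br)c1Oc1cc(Br)ccc1O | intermediate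
13 | 3,4-dibromo-2-(5-bromo-2-hydroxyphenoxy)phenol | Oc1ccc(Br)cc1Oc1c(O)ccc(Br)c1Br | target

**Step count and risks**

Total steps: 9. Longest linear sequence: 8 (steps 1–4 and 6–9); step 5 is a one-step side branch.

Steps most likely to fail:

1. Step 6. Protodesilylation of the diene, or decomposition of the brominated dielectrophile under the Lewis acid, may outrun the two C–C bond formations, and the crowded aryloxy terminus may add slowly. The fallback gives up the annulation; it sets out from 3 and comes back at 12. Phenol 3 is arylated with commercial 4-bromo-2-fluorobenzaldehyde (K2CO3, DMF, 100 °C), by nucleophilic aromatic substitution of the fluoride ortho to the formyl group. This should give 4-bromo-2-(2,3-dibromo-6-methoxyphenoxy)benzaldehyde F1. Baeyer–Villiger oxidation with mCPBA in CH2Cl2 should give 4-bromo-2-(2,3-dibromo-6-methoxyphenoxy)phenyl formate F2. Methanolysis with K2CO3 in MeOH then releases 12, which goes on to step 9.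

2. Step 1. Kinetic deprotonation at a ring position other than the one between OMe and Br, or loss of LiBr to an aryne before the borate captures the anion, may erode the regiochemistry. The fallback sets out from 1 and comes back at 3. Compound 1 is lithiated with pre-formed lithium diisopropylamide in THF at −78 °C under equilibrating conditions, where the anion between OMe and Br is the thermodynamic one, and quenched with DMF. This should give 2,3-dibromo-6-methoxybenzaldehyde F3, which can be freed from isomers by crystallisation. Baeyer–Villiger oxidation (mCPBA, CH2Cl2) should give 2,3-dibromo-6-methoxyphenyl formate F4, and K2CO3 in MeOH then gives 3.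

3. Step 2. Self-condensation of the chloroketoester enolate may outcompete O-alkylation by the hindered phenoxide. The fallback sets out from 3 and comes back at 5. Phenol 3 is alkylated with methyl (E)-4-bromo-3-methoxybut-2-enoate (K2CO3, acetone, reflux), an allylic bromide that has no acidic methylene and cannot self-condense. This should give methyl (E)-4-(2,3-dibromo-6-methoxyphenoxy)-3-methoxybut-2-enoate F5. Hydrolysis of the enol ether (aq. HCl, THF, 20 °C) then gives 5.

**Further compounds**

F1 | step 6 | 4-bromo-2-(2,3-dibromo-6-methoxyphenoxy)benzaldehyde | COc1ccc(Br)c(Br)c1Oc1cc(Br)ccc1C=O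
F2 | step 6 | 4-bromo-2-(2,3-dibromo-6-methoxyphenoxy)phenyl formate | COc1ccc(Br)c(Br)c1Oc1cc(Br)ccc1OC=O
F3 | step 1 | 2,3-dibromo-6-methoxybenzaldehyde | COc1ccc(Br)c(Br)c1C=O
F4 | step 1 | 2,3-dibromo-6-methoxyphenyl formate | COc1ccc(Br)c(Br)c1OC=O
F5 | step 2 | methyl (E)-4-(2,3-dibromo-6-methoxyphenoxy)-3-methoxybut-2-enoate | COC(=O)/C=C(/OC)COc1c(OC)ccc(Br)c1Br
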